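By 50.0 min the east run held 40% left-handed product against 0% right-handed product, more of the first, in percent of the two substrates charged together. So I asked how fast right-handed substrate goes late in a run, where east read 1% left-handed substrate at 90.0 min.

| flask | left-handed substrate | right-handed substrate | gas | free catalyst | impurity | remark | time |
|---|---|---|---|---|---|---|---|
| east | 0.25 M | 0.25 M | 96 mM (held) | 0.25 mM | 80 µM | run made earlier |  |
| north | 0.25 M | 0.25 M | 96 mM (held) | 0.25 mM | 130 µM | run made earlier |  |
| south-east | 0.50 M | 0.50 M | 96 mM (held) | 0.25 mM | 57 µM | run made earlier |  |
| elm | 0.25 M | 0.25 M | 96 mM (held) | 0.25 mM | 57 µM |  | 2.0 h |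
| cedar | 0.25 M | 0.25 M | 96 mM (held) | 0.25 mM | 57 µM |  | 3.0 h |

| run | time / min | left-handed product / % | right-handed product / % | left-handed substrate / % |
|---|---|---|---|---|
| east | 25.0 | 19 | 0 | 26 |
| east | 50.0 | 40 | 0 | 14 |
| east | 80.0 | 47 | 4 | 0 |
| east | 90.0 | 48 | 4 | 1 |
| north | 8.00 | 3 | 0 | 43 |
| north | 20.0 | 15 | 0 | 37 |
| north | 40.0 | 28 | 0 | 22 |
| north | 90.0 | 45 | 5 | 3 |
| south-east | 12.0 | 7 | 0 | 43 |
| south-east | 30.0 | 10 | 1 | 36 |
| south-east | 60.0 | 27 | 1 | 20 |
| south-east | 90.0 | 41 | 1 | 10 |

(each reading ± 1.5 percentage points)

- free catalyst is single-handed; left-handed substrate and right-handed substrate are mirror images of each other, charged as a racemate, each of them at the stated concentration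
- at the start none of reagent is dissolved
- the analysis behind the earlier runs scatters by 1.5 percentage points, standard deviation
- what may be going on: free catalyst + impurity -> spent catalyst; free catalyst <-> dormant form; reagent + free catalyst + left-handed substrate -> free catalyst + left-handed product; reagent + free catalyst + right-handed substrate -> free catalyst + right-handed product; gas <-> reagent
- an excess is below zero if the other one leads

- the winner by excess of left-handed product over right-handed product in the product; "neither" if no more than 2 percentage points parts them (elm / cedar / neither)
- excess of left-handed product over right-handed product in the product at the end, elm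
- excess of left-handed product over right-handed product in the product at the end, cedar

I reckoned right-handed product two ways. At 90.0 min, east and north averaged 4.50%. Spread evenly from the start, that is 0.0300 /h as a fraction of the charge. Read from the late stretches instead, east rose 0.0800 /h and north 0.0600 /h, a mean of 0.0700 /h, faster than the even pace.

The two ways part, so one cheats, and south-east shows which. At 90.0 min it still held 10% left-handed substrate and read 1% right-handed product, less than the 4.50% of east and north. The even pace puts 4.50% of right-handed product into south-east at that time, against its reading of 1%, so I dropped the average and kept the late slope.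

Dividing that slope by the 45.5% of right-handed substrate that the charge less the average leaves at 90.0 min gives 0.154 /h, the late right-handed rate constant: the pseudo-first-order fraction of remaining right-handed substrate turned over per hour, as read over the late stretches of east and north. It is a rough reading, since each point scatters by 1.5 percentage points.

I started elm and cedar from that 45.5% at 90.0 min and took left-handed product as 0.5 of the charge, so the excess is S over one minus S, with S the fraction of right-handed substrate remaining. That gave me 72.8% for elm and 56.6% for cedar. The forecast named elm, with 79% and 70%, higher than mine, reasoning of right-handed product that “It keeps creeping up after the left-handed substrate is gone, so excess falls with time”.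

    free catalyst + impurity → spent catalyst (k = 6270 /M/min)
    free catalyst ⇌ dormant form (K = 0.500, k = 0.127 /min)
    reagent + free catalyst + left-handed substrate → free catalyst + left-handed product (k = 13300 /M²/min)
    reagent + free catalyst + right-handed substrate → free catalyst + right-handed product (k = 287 /M²/min)
    gas ⇌ reagent, rate k5*(csat - [reagent]) (kL = 0.0563 /min)

The winner was elm, with 71.5% against 52.9% for cedar. In elm, reagent stood at 37.2% of its saturation at 1.00 h and at 84.2% at 2.00 h. Starting from cedar's 34.6% right-handed substrate at 3.00 h, 0.154 /h over the next 5.00 h gave me 16.0%, and cedar read at 8.0 h held 12.9%.

All runs come from a simulation on assumed constants; noise was put on by code.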